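**Retrosynthetic overview**
1. The strategy rests on the benzene ring of the 4-hydroxybenzoate, the only ring of the target: C1' carries the ester carbonyl, C4' (para) carries OH, and C2', C3', C5', C6' are plain CH. This is the pattern a propiolate ester (C1', C2') and 1-methoxy-3-(trimethylsilyloxy)butadiene (C3'–C6') give by [4+2] addition, forming C2'–C3' and C6'–C1', followed by loss of methanol.
2. Target 16 comes from its primary silyl ether 15; 15 comes from glyceryl propiolate 11 and diene 12; 11 comes from alcohol 9 and propiolic acid; 9 comes from diol 8 and acetonide 7.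
3. The triene is disconnected at C4=C5 of the dodecatrienyl chain: Julia–Kocienski olefination of (2E,4E)-octa-2,4-dienal with a phenyltetrazolyl sulfone that already carries the glycerol ether.
4. The sulfone comes from (R)-solketal, which supplies glycerol C2 (the only stereocentre), by O-alkylation with 1-bromo-4-chlorobutane, thiolate displacement and oxidation.
5. Ring order: the dioxolane of solketal is a temporary ring, opened in step 5; the benzene ring is the only ring built, in step 8.

Key step: step 8

Remark: the target is a 1-O-alkyl-2-O-acyl-sn-glycerol, (S) at C2. The same spatial arrangement carries the descriptor (R) in the silylated compounds 9–15 only because the silyloxymethyl arm gains CIP priority.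

**Route**

Step 1
Reactants: 1 (R)-solketal; 2 1-bromo-4-chlorobutane
Product: 3 (4R)-4-[(4-chlorobutoxy)methyl]-2,2-dimethyl-1,3-dioxolane
Conditions: NaH, DMF, 0 °C → rt; 2 in excess (3 equiv)
Reagents that add atoms: none
Why: Williamson ether synthesis in which the alkoxide of 1 displaces bromide, the better leaving group, so the chloride is kept for step 2; the stereocentre is not a reacting atom.

Step 2
Reactants: 3 (4R)-4-[(4-chlorobutoxy)methyl]-2,2-dimethyl-1,3-dioxolane
Product: 4 5-[(4-{[(4R)-2,2-dimethyl-1,3-dioxolan-4-yl]methoxy}butyl)sulfanyl]-1-phenyl-1H-tetrazole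
Conditions: 1-phenyl-1H-tetrazole-5-thiol, K2CO3, NaI (cat.), DMF, 60 °C
Reagents that add atoms: 1-phenyl-1H-tetrazole-5-thiol, Sc1nnnn1-c1ccccc1
Why: SN2 S-alkylation of the soft tetrazolethiolate at the primary chloride, helped by in situ Finkelstein exchange to the iodide.

Step 3
Reactants: 4 the tetrazolyl sulfide
Product: 5 5-[(4-{[(4R)-2,2-dimethyl-1,3-dioxolan-4-yl]methoxy}butyl)sulfonyl]-1-phenyl-1H-tetrazole
Conditions: (NH4)6Mo7O24·4H2O (cat.), 30% H2O2, EtOH, 0 °C → rt
Reagents that add atoms: hydrogen peroxide, OO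
Why: Molybdate-catalysed peroxide oxidation of a sulfide to the sulfone, the standard preparation of Julia–Kocienski sulfones, in a medium the acetonide should tolerate.

Step 4
Reactants: 5 the tetrazolyl sulfone; 6 (2E,4E)-octa-2,4-dienal
Product: 7 (4R)-4-{[(4E,6E,8E)-dodeca-4,6,8-trien-1-yloxy]methyl}-2,2-dimethyl-1,3-dioxolane
Conditions: KN(SiMe3)2, DME, −60 °C; 6 added after 20 min; → rt
Reagents that add atoms: none
Why: Julia–Kocienski olefination: the potassium sulfonyl carbanion adds 1,2 to the dienal through an open transition state, and Smiles rearrangement with anti elimination of SO2 and tetrazololate should give the new C4=C5 bond as the E isomer, the two existing E double bonds of 6 being carried over unchanged.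

Step 5
Reactants: 7 the triene acetonide
Product: 8 (2S)-3-[(4E,6E,8E)-dodeca-4,6,8-trien-1-yloxy]propane-1,2-diol
Conditions: AcOH–H2O (4:1), THF, 40 °C
Reagents that add atoms: none
Why: Acid-catalysed acetal hydrolysis under mild conditions that should leave the non-allylic ether and the conjugated triene untouched; both glycerol C–O bonds stay intact, so C2 keeps its configuration.

Step 6
Reactants: 8 the 1-O-alkyl-sn-glycerol
Product: 9 (2R)-1-[(tert-butyldimethylsilyl)oxy]-3-[(4E,6E,8E)-dodeca-4,6,8-trien-1-yloxy]propan-2-ol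
Conditions: TBSCl (1.05 equiv), imidazole, CH2Cl2, −10 °C → 0 °C
Reagents that add atoms: tert-butyldimethylsilyl chloride, CC(C)(C)[Si](C)(C)Cl
Why: Silylation of a 1,2-diol with a bulky chlorosilane is selective for the primary hydroxyl on steric grounds.

Step 7
Reactants: 9 the secondary alcohol; 10 propiolic acid
Product: 11 (2R)-1-[(tert-butyldimethylsilyl)oxy]-3-[(4E,6E,8E)-dodeca-4,6,8-trien-1-yloxy]propan-2-yl prop-2-ynoate
Conditions: DCC, DMAP (5 mol %), CH2Cl2, −20 °C → 0 °C
Reagents that add atoms: none
Why: Steglich esterification, run cold with little DMAP to limit conjugate addition to the ynoate; the alcohol C–O bond is not broken, so the configuration is retained.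

Step 8
Reactants: 11 the glyceryl propiolate; 12 Danishefsky's diene, (E)-1-methoxy-3-(trimethylsilyloxy)buta-1,3-diene
Product: 15 (2R)-1-[(tert-butyldimethylsilyl)oxy]-3-[(4E,6E,8E)-dodeca-4,6,8-trien-1-yloxy]propan-2-yl 4-hydroxybenzoate, via methoxycyclohexadiene cycloadduct 13 (not isolated), via aryl trimethylsilyl ether 14 (not isolated)
Conditions: 12 (2.5 equiv), BHT (cat.), toluene, 90 °C, dark; then 0.1 M HCl, THF, 0 °C, 20 min
Reagents that add atoms: none
Why: Diels–Alder reaction of an alkynoate with a 1-alkoxy-3-siloxybutadiene followed by aromatising elimination, the known way from propiolate esters to 4-hydroxybenzoates; the cycloaddition is concerted but asynchronous, the nucleophilic CH2 terminus of 12 bonding to the ynoate β-carbon (C2'–C3') and the methoxy-bearing terminus to the α-carbon (C6'–C1'). The benzene ring is thus closed by an intermolecular [4+2] annulation that forms two C–C bonds and gives 1,4-cyclohexadiene 13, whose doubly allylic methoxy group leaves as methanol (1,4-elimination, completed on acidification) to give aryl silyl ether 14, which the dilute acid hydrolyses to the phenol. No lasting stereocentre is made: the methoxy-bearing carbon of 13 forms as both epimers and becomes planar on aromatisation, and glycerol C2 is remote from every bond made or broken. The step needs regioselectivity (OH para to the ester) and chemoselectivity over the chain triene; the first follows from the reinforcing donor pattern of the diene (largest HOMO coefficient at CH2) matched with the ynoate LUMO (largest coefficient at the β-carbon), the second from the electron-rich diene, used in excess, adding to the electron-poor alkyne far faster than the unactivated all-E triene, whose intramolecular addition would need a macrocyclic transition state. The short, cold acid treatment should spare the primary tert-butyldimethylsilyl ether, the secondary ester and the triene.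

Step 9
Reactants: 15 the primary silyl ether
Product: 16 (2S)-1-[(4E,6E,8E)-dodeca-4,6,8-trien-1-yloxy]-3-hydroxypropan-2-yl 4-hydroxybenzoate (target)
Conditions: HF·pyridine, pyridine, THF, 0 °C; NaHCO3 quench to pH 7; chromatography on boric acid-treated silica
Reagents that add atoms: none
Why: Fluoride-mediated Si–O cleavage in a pyridine-buffered, weakly acidic medium, where no alkoxide is formed and migration of the benzoate from O2 to the freed primary oxygen should be suppressed; phenol, ester and triene are inert to the reagent.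

**Compound list**
1 | (R)-solketal, [(4R)-2,2-dimethyl-1,3-dioxolan-4-yl]methanol | OC[C@@H]1COC(C)(C)O1 | starting material
2 | 1-bromo-4-chlorobutane | ClCCCCBr | starting material
3 | (4R)-4-[(4-chlorobutoxy)methyl]-2,2-dimethyl-1,3-dioxolane | ClCCCCOC[C@@H]1COC(C)(C)O1 | intermediate
4 | 5-[(4-{[(4R)-2,2-dimethyl-1,3-dioxolan-4-yl]methoxy}butyl)sulfanyl]-1-phenyl-1H-tetrazole | c1ccc(cc1)-n2nnnc2SCCCCOC[C@@H]3COC(C)(C)O3 | intermediate
5 | 5-[(4-{[(4R)-2,2-dimethyl-1,3-dioxolan-4-yl]methoxy}butyl)sulfonyl]-1-phenyl-1H-tetrazole | c1ccc(cc1)-n2nnnc2S(=O)(=O)CCCCOC[C@@H]3COC(C)(C)O3 | intermediate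
6 | (2E,4E)-octa-2,4-dienal | CCC/C=C/C=C/C=O | starting material
7 | (4R)-4-{[(4E,6E,8E)-dodeca-4,6,8-trien-1-yloxy]methyl}-2,2-dimethyl-1,3-dioxolane | CCC/C=C/C=C/C=C/CCCOC[C@@H]1COC(C)(C)O1 | intermediate
8 | (2S)-3-[(4E,6E,8E)-dodeca-4,6,8-trien-1-yloxy]propane-1,2-diol | CCC/C=C/C=C/C=C/CCCOC[C@H](CO)O | intermediate
9 | (2R)-1-[(tert-butyldimethylsilyl)oxy]-3-[(4E,6E,8E)-dodeca-4,6,8-trien-1-yloxy]propan-2-ol | CCC/C=C/C=C/C=C/CCCOC[C@H](CO[Si](C)(C)C(C)(C)C)O | intermediate
10 | propiolic acid | C#CC(=O)O | starting material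
11 | (2R)-1-[(tert-butyldimethylsilyl)oxy]-3-[(4E,6E,8E)-dodeca-4,6,8-trien-1-yloxy]propan-2-yl prop-2-ynoate | CCC/C=C/C=C/C=C/CCCOC[C@H](CO[Si](C)(C)C(C)(C)C)OC(=O)C#C | intermediate
12 | Danishefsky's diene, (E)-1-methoxy-3-(trimethylsilyloxy)buta-1,3-diene | CO/C=C/C(=C)O[Si](C)(C)C | starting material
13 | (2R)-1-[(tert-butyldimethylsilyl)oxy]-3-[(4E,6E,8E)-dodeca-4,6,8-trien-1-yloxy]propan-2-yl 6-methoxy-4-[(trimethylsilyl)oxy]cyclohexa-1,4-diene-1-carboxylate (both C6 epimers) | CCC/C=C/C=C/C=C/CCCOC[C@H](CO[Si](C)(C)C(C)(C)C)OC(=O)C1=CCC(O[Si](C)(C)C)=CC1OC | intermediate (not isolated)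
14 | (2R)-1-[(tert-butyldimethylsilyl)oxy]-3-[(4E,6E,8E)-dodeca-4,6,8-trien-1-yloxy]propan-2-yl 4-[(trimethylsilyl)oxy]benzoate | CCC/C=C/C=C/C=C/CCCOC[C@H](CO[Si](C)(C)C(C)(C)C)OC(=O)c1ccc(O[Si](C)(C)C)cc1 | intermediate (not isolated)
15 | (2R)-1-[(tert-butyldimethylsilyl)oxy]-3-[(4E,6E,8E)-dodeca-4,6,8-trien-1-yloxy]propan-2-yl 4-hydroxybenzoate | CCC/C=C/C=C/C=C/CCCOC[C@H](CO[Si](C)(C)C(C)(C)C)OC(=O)c1ccc(O)cc1 | intermediate
16 | (2S)-1-[(4E,6E,8E)-dodeca-4,6,8-trien-1-yloxy]-3-hydroxypropan-2-yl 4-hydroxybenzoate | CCC/C=C/C=C/C=C/CCCOC[C@H](CO)OC(=O)c1ccc(O)cc1 | target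

**Totals**
Total step count: 9.
Longest linear sequence: 9 steps, from 1 to 16.

**Steps most likely to fail**

Step 4. With a conjugated aldehyde the addition–Smiles–elimination sequence may lose E selectivity at the new C4=C5 bond, and vinylogous deprotonation of the dienal by the sulfonyl anion may lower conversion. The fallback sets out from 1 and comes back at 7, fixing the C4=C5 geometry by syn hydrometalation and a stereoretentive cross-coupling. Alkylation of 1 with 5-chloropent-1-yne (NaH, NaI cat., DMF) should give (4R)-2,2-dimethyl-4-[(pent-4-yn-1-yloxy)methyl]-1,3-dioxolane F1. Hydroboration with pinacolborane (Cp2ZrHCl cat., Et3N, 60 °C) should give the E-alkenylboronate 2-[(1E)-5-{[(4R)-2,2-dimethyl-1,3-dioxolan-4-yl]methoxy}pent-1-en-1-yl]-4,4,5,5-tetramethyl-1,3,2-dioxaborolane F2. Suzuki–Miyaura coupling of F2 (Pd(PPh3)4, aqueous K3PO4, THF) with (1E,3E)-1-iodohepta-1,3-diene F3, made from (E)-hex-2-enal by Takai olefination (CrCl2, CHI3, THF), should give 7 with all three double bonds E.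

Step 8. Aromatisation may stall at the cyclohexadiene stage, the ynoate may oligomerise or the diene hydrolyse before cycloaddition at the required temperature, the chain triene may compete as a diene, and the acid work-up may begin to remove the primary silyl ether. The fallback sets out from 9 and comes back at 16, introducing the ring ready-made. Steglich esterification of 9 with 4-[(tert-butyldimethylsilyl)oxy]benzoic acid (EDC·HCl, DMAP, CH2Cl2) should give (2R)-1-[(tert-butyldimethylsilyl)oxy]-3-[(4E,6E,8E)-dodeca-4,6,8-trien-1-yloxy]propan-2-yl 4-[(tert-butyldimethylsilyl)oxy]benzoate F4. Removal of both silyl ethers with HF·pyridine–pyridine in THF at 0 °C should then give 16.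

Step 9. During desilylation or purification the benzoate may migrate from the secondary O2 to the freed primary oxygen. The fallback sets out from 8 and comes back at 16. It uses a more labile silyl group that falls off in the acid work-up of the ring-forming step, so no fluoride step and no separate handling of a protected 2-acylglycerol is needed.
- Silylation of 8 with TESCl–imidazole at −20 °C should give (2R)-1-[(4E,6E,8E)-dodeca-4,6,8-trien-1-yloxy]-3-[(triethylsilyl)oxy]propan-2-ol F5.
- Esterification as in step 7 should give the propiolate (2R)-1-[(4E,6E,8E)-dodeca-4,6,8-trien-1-yloxy]-3-[(triethylsilyl)oxy]propan-2-yl prop-2-ynoate F6.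
- Cycloaddition with 12 as in step 8 should give, without isolation, the triethylsilyl-series methoxycyclohexadiene cycloadduct F7 and, after loss of methanol, the triethylsilyl-series aryl trimethylsilyl ether F8.
- Prolonged treatment with 0.1 M HCl in THF–MeOH at 0 °C should hydrolyse F8 first to the triethylsilyl-protected 4-hydroxybenzoate F9 and then to 16, under conditions that stay non-basic throughout.

**Further compounds**
F1 | step 4 | (4R)-2,2-dimethyl-4-[(pent-4-yn-1-yloxy)methyl]-1,3-dioxolane | C#CCCCOC[C@@H]1COC(C)(C)O1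
F2 | step 4 | 2-[(1E)-5-{[(4R)-2,2-dimethyl-1,3-dioxolan-4-yl]methoxy}pent-1-en-1-yl]-4,4,5,5-tetramethyl-1,3,2-dioxaborolane | CC1(C)OB(/C=C/CCCOC[C@@H]2COC(C)(C)O2)OC1(C)C
F3 | step 4 | (1E,3E)-1-iodohepta-1,3-diene | CCC/C=C/C=C/I
F4 | step 8 | (2R)-1-[(tert-butyldimethylsilyl)oxy]-3-[(4E,6E,8E)-dodeca-4,6,8-trien-1-yloxy]propan-2-yl 4-[(tert-butyldimethylsilyl)oxy]benzoate | CCC/C=C/C=C/C=C/CCCOC[C@H](CO[Si](C)(C)C(C)(C)C)OC(=O)c1ccc(O[Si](C)(C)C(C)(C)C)cc1
F5 | step 9 | (2R)-1-[(4E,6E,8E)-dodeca-4,6,8-trien-1-yloxy]-3-[(triethylsilyl)oxy]propan-2-ol | CCC/C=C/C=C/C=C/CCCOC[C@H](CO[Si](CC)(CC)CC)O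
F6 | step 9 | (2R)-1-[(4E,6E,8E)-dodeca-4,6,8-trien-1-yloxy]-3-[(triethylsilyl)oxy]propan-2-yl prop-2-ynoate | CCC/C=C/C=C/C=C/CCCOC[C@H](CO[Si](CC)(CC)CC)OC(=O)C#C
F7 | step 9 | (2R)-1-[(4E,6E,8E)-dodeca-4,6,8-trien-1-yloxy]-3-[(triethylsilyl)oxy]propan-2-yl 6-methoxy-4-[(trimethylsilyl)oxy]cyclohexa-1,4-diene-1-carboxylate (both C6 epimers, not isolated) | CCC/C=C/C=C/C=C/CCCOC[C@H](CO[Si](CC)(CC)CC)OC(=O)C1=CCC(O[Si](C)(C)C)=CC1OC
F8 | step 9 | (2R)-1-[(4E,6E,8E)-dodeca-4,6,8-trien-1-yloxy]-3-[(triethylsilyl)oxy]propan-2-yl 4-[(trimethylsilyl)oxy]benzoate (not isolated) | CCC/C=C/C=C/C=C/CCCOC[C@H](CO[Si](CC)(CC)CC)OC(=O)c1ccc(O[Si](C)(C)C)cc1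
F9 | step 9 | (2R)-1-[(4E,6E,8E)-dodeca-4,6,8-trien-1-yloxy]-3-[(triethylsilyl)oxy]propan-2-yl 4-hydroxybenzoate (not isolated) | CCC/C=C/C=C/C=C/CCCOC[C@H](CO[Si](CC)(CC)CC)OC(=O)c1ccc(O)cc1
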